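The undecyl side chain is cut between C-2′ and C-3′ (numbered from C-3 of the isochromanone). The key step exploits the 1,4-relationship between C-3′ and the ketone carbon C-6′: the unit C-3′ to C-6′ is a ring-opened acylcyclopropane. A nickel-catalysed reductive ring-opening alkylation joins the primary bromide of (S)-3-(2-bromoethyl)-6,8-dimethoxyisochroman-1-one to a ring CH2 of cyclopropyl pentyl ketone, forming the C-2′–C-3′ bond and unmasking the linear ketone in one operation. The lactone ring and the C-3 stereocentre come from an ortho-lithiated 2,4-dimethoxybenzamide and (R)-2-(2-bromoethyl)oxirane; chelation-controlled 8-O-demethylation completes the synthesis.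

Key step: step 4

Assumption: (R)-2-(2-bromoethyl)oxirane is taken as a commercial enantiopure building block; it would otherwise be made by hydrolytic kinetic resolution of the racemate.

Step 1
Reactants: 1 2,4-dimethoxybenzoyl chloride
Product: 2 N,N-diethyl-2,4-dimethoxybenzamide
Conditions: Et2NH (1.2 equiv), 2 M NaOH, CH2Cl2, 0 °C to rt
Reagents that add atoms: diethylamine, CCNCC
Why: Schotten–Baumann acylation of a secondary amine by an aroyl chloride should give the tertiary amide, which serves as the ortho-directing group and as the latent lactone carbonyl.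

Step 2
Reactants: 2 N,N-diethyl-2,4-dimethoxybenzamide, 3 (R)-2-(2-bromoethyl)oxirane
Product: 6 (S)-3-(2-bromoethyl)-6,8-dimethoxyisochroman-1-one, via ortho-lithiated amide 4 (not isolated), via hydroxy amide 5 (not isolated)
Conditions: s-BuLi, TMEDA, THF, −78 °C; 3, BF3·OEt2 (3 equiv), −78 °C; 1 M HCl quench; then TsOH·H2O (1.2 equiv), toluene, reflux
Reagents that add atoms: none
Why: Amide-directed ortho-metalation should lithiate C-6, the only free position ortho to the amide, BF3-promoted SN2 opening of the epoxide at its unsubstituted CH2 carries the stereocentre over unchanged (the descriptor turns from R to S only through the CIP priorities), and acid-promoted attack of the secondary alcohol on the neighbouring amide closes the six-membered lactone with loss of diethylamine.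

Step 3
Reactants: 7 cyclopropanecarbonitrile, 8 n-pentylmagnesium bromide
Product: 10 1-cyclopropylhexan-1-one, via magnesium ketimide 9 (not isolated)
Conditions: Et2O, 0 °C to reflux; then 2 M HCl, 0 °C to rt
Reagents that add atoms: water, O
Why: Grignard addition to a nitrile stops at the N-magnesio ketimine, so no tertiary alcohol can form, and cold dilute acid should hydrolyse it to the ketone without opening the cyclopropane.

Step 4
Reactants: 6 (S)-3-(2-bromoethyl)-6,8-dimethoxyisochroman-1-one, 10 1-cyclopropylhexan-1-one
Product: 12 (R)-6,8-dimethoxy-3-(6-oxoundecyl)isochroman-1-one, via silyl enol ether 11 (not isolated)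
Conditions: 10 (2.5 equiv), NiCl2·glyme (10 mol %), 4,4′,4″-tri-tert-butylterpyridine (10 mol %), Mn powder, TMSCl, DMA, 40 °C, slow addition of 6; then 1 M HCl, THF, rt
Reagents that add atoms: none
Why: Proposed new method: the terpyridine–nickel catalyst, reduced by Mn, is expected to open the TMSCl-activated acylcyclopropane 10 at a ring CH2 (strain-driven, SN2-type oxidative addition) to a γ-nickelated silyl enol ether, which captures the primary radical formed from bromide 6 by halogen abstraction; C(sp3)–C(sp3) reductive elimination then forms the C-2′–C-3′ bond, and the acid work-up hydrolyses silyl enol ether 11 to the ketone. The closest known reaction types are the nickel-catalysed reductive ring-opening alkylation of aryl cyclopropyl ketones with primary alkyl bromides and the silyl-chloride-assisted nickel-catalysed reductive conjugate addition of alkyl halides to dialkyl enones; new here is the dialkyl cyclopropyl ketone, for which the silyl chloride must supply the activation that an aryl ketone provides by itself. No ring is closed (the cyclopropane is opened) and no stereocentre is formed; C-3 lies two carbons away from the radical centre and should keep its configuration. The step needs cross-coupling to outrun homocoupling, reduction and β-hydride elimination of the bromide, which the excess of 10 and the slow addition of 6 are meant to secure. Only one ring-opened constitution can arise, because the two C(α)–CH2 bonds of the unsubstituted cyclopropane are equivalent. The lactone and the aryl methyl ethers should be inert to the nickel/manganese system, and the new ketone stays masked as its silyl enol ether until work-up.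

Step 5
Reactants: 12 (R)-6,8-dimethoxy-3-(6-oxoundecyl)isochroman-1-one
Product: 14 (R)-8-hydroxy-6-methoxy-3-(6-oxoundecyl)isochroman-1-one, via dichloroboryl ether 13 (not isolated)
Conditions: BCl3 (2.2 equiv), CH2Cl2, −78 to 0 °C; then H2O
Reagents that add atoms: none
Why: Chelation-controlled Lewis-acid ether cleavage: BCl3 is held between the lactone carbonyl and the peri 8-methoxy oxygen, so chloride should remove only that methyl group and leave the 6-methoxy group, the ketone and C-3 untouched.

Compound list
1 | 2,4-dimethoxybenzoyl chloride | COc1ccc(C(=O)Cl)c(OC)c1 | starting material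
2 | N,N-diethyl-2,4-dimethoxybenzamide | CCN(CC)C(=O)c1ccc(OC)cc1OC | intermediate
3 | (R)-2-(2-bromoethyl)oxirane | BrCC[C@@H]1CO1 | starting material
4 | [2-(diethylcarbamoyl)-3,5-dimethoxyphenyl]lithium (ortho-lithiated amide, not isolated) | [Li]c1cc(OC)cc(OC)c1C(=O)N(CC)CC | intermediate
5 | N,N-diethyl-2-[(2S)-4-bromo-2-hydroxybutyl]-4,6-dimethoxybenzamide (hydroxy amide, not isolated) | BrCC[C@@H](O)Cc1cc(OC)cc(OC)c1C(=O)N(CC)CC | intermediate
6 | (S)-3-(2-bromoethyl)-6,8-dimethoxyisochroman-1-one | BrCC[C@@H]1Cc2cc(OC)cc(OC)c2C(=O)O1 | intermediate
7 | cyclopropanecarbonitrile | N#CC1CC1 | starting material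
8 | n-pentylmagnesium bromide | CCCCC[Mg]Br | starting material
9 | N-bromomagnesio 1-cyclopropylhexan-1-imine (magnesium ketimide, not isolated) | CCCCCC(=N[Mg]Br)C1CC1 | intermediate
10 | 1-cyclopropylhexan-1-one (cyclopropyl pentyl ketone) | CCCCCC(=O)C1CC1 | intermediate
11 | (R)-6,8-dimethoxy-3-[6-(trimethylsilyloxy)undec-5-en-1-yl]isochroman-1-one (silyl enol ether, alkene geometry not defined, not isolated) | CCCCCC(O[Si](C)(C)C)=CCCCC[C@@H]1Cc2cc(OC)cc(OC)c2C(=O)O1 | intermediate
12 | (R)-6,8-dimethoxy-3-(6-oxoundecyl)isochroman-1-one | CCCCCC(=O)CCCCC[C@@H]1Cc2cc(OC)cc(OC)c2C(=O)O1 | intermediate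
13 | (R)-8-(dichloroboryloxy)-6-methoxy-3-(6-oxoundecyl)isochroman-1-one (dichloroboryl ether, not isolated) | CCCCCC(=O)CCCCC[C@@H]1Cc2cc(OC)cc(OB(Cl)Cl)c2C(=O)O1 | intermediate
14 | (R)-8-hydroxy-6-methoxy-3-(6-oxoundecyl)isochroman-1-one (CNP0370634.1) | CCCCCC(=O)CCCCC[C@@H]1Cc2cc(OC)cc(O)c2C(=O)O1 | target

Total step count: 5
Longest linear sequence: 4 steps (steps 1, 2, 4, 5); step 3 is a one-step side branch.

Steps most likely to fail

1. Step 4 (Proposed new method). The nickel catalyst may fail to open the weakly activated dialkyl acylcyclopropane, so that homocoupling, reduction or β-hydride elimination of the alkyl bromide outruns the cross-coupling. The fallback uses known chemistry, sets out from 10 and 6 and comes back at 12. Ketone 10 is opened with 48 % HBr to 1-bromononan-4-one F1, which is protected with ethylene glycol (TsOH, toluene, water separator) as 2-(3-bromopropyl)-2-pentyl-1,3-dioxolane F2 and converted with Mg in THF into [3-(2-pentyl-1,3-dioxolan-2-yl)propyl]magnesium bromide F3. Copper-catalysed alkyl–alkyl coupling of this Grignard reagent with bromide 6 (Li2CuCl4 cat., THF/NMP, −20 to 0 °C, slow addition of the Grignard reagent) forms the same C-2′–C-3′ bond and should give (R)-6,8-dimethoxy-3-[5-(2-pentyl-1,3-dioxolan-2-yl)pentyl]isochroman-1-one F4. Aqueous HCl in THF then removes the ketal and returns to 12.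

2. Step 2. The ortho-lithiated amide may open the BF3-activated epoxide sluggishly or attack the primary bromide instead, and the hindered diethylamide may resist lactonisation. The fallback sets out from epoxide 3 and comes back at 6, introducing the carbonyl carbon last. 1-Bromo-3,5-dimethoxybenzene F5 is converted (Mg, THF) into 3,5-dimethoxyphenylmagnesium bromide F6, which should open 3 at the terminal carbon under CuI catalysis (−30 °C, then dilute HCl) to (S)-4-bromo-1-(3,5-dimethoxyphenyl)butan-2-ol F7. N-Bromosuccinimide (MeCN, 0 °C) should brominate the ring ortho to the side chain and para to a methoxy group to give (S)-4-bromo-1-(2-bromo-3,5-dimethoxyphenyl)butan-2-ol F8. Palladium-catalysed carbonylative lactonisation (CO 1 atm, Pd(OAc)2, Xantphos, K2CO3, toluene, 90 °C) then closes the lactone to 6.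

3. Step 5. The two aryl methyl ethers may be discriminated incompletely, or the side-chain ketone may sequester the Lewis acid, leading to under- or over-cleavage. The fallback sets out from 12 and comes back at 14, replacing selective cleavage by exhaustive cleavage and selective re-methylation. Excess BBr3 (CH2Cl2, −78 to 0 °C) should cleave both ethers to (R)-6,8-dihydroxy-3-(6-oxoundecyl)isochroman-1-one F9. MeI (1.05 equiv) with K2CO3 in acetone at rt should then methylate only the free 6-hydroxyl, because the 8-hydroxyl is hydrogen-bonded to the lactone carbonyl and far less nucleophilic, giving 14.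

Further compounds
F1 | step 4 | 1-bromononan-4-one | BrCCCC(=O)CCCCC
F2 | step 4 | 2-(3-bromopropyl)-2-pentyl-1,3-dioxolane | BrCCCC1(CCCCC)OCCO1
F3 | step 4 | [3-(2-pentyl-1,3-dioxolan-2-yl)propyl]magnesium bromide | Br[Mg]CCCC1(CCCCC)OCCO1
F4 | step 4 | (R)-6,8-dimethoxy-3-[5-(2-pentyl-1,3-dioxolan-2-yl)pentyl]isochroman-1-one | CCCCCC1(CCCCC[C@@H]2Cc3cc(OC)cc(OC)c3C(=O)O2)OCCO1
F5 | step 2 | 1-bromo-3,5-dimethoxybenzene | COc1cc(Br)cc(OC)c1
F6 | step 2 | 3,5-dimethoxyphenylmagnesium bromide | COc1cc([Mg]Br)cc(OC)c1
F7 | step 2 | (S)-4-bromo-1-(3,5-dimethoxyphenyl)butan-2-ol | BrCC[C@@H](O)Cc1cc(OC)cc(OC)c1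
F8 | step 2 | (S)-4-bromo-1-(2-bromo-3,5-dimethoxyphenyl)butan-2-ol | BrCC[C@@H](O)Cc1cc(OC)cc(OC)c1Br
F9 | step 5 | (R)-6,8-dihydroxy-3-(6-oxoundecyl)isochroman-1-one | CCCCCC(=O)CCCCC[C@@H]1Cc2cc(O)cc(O)c2C(=O)O1
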